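The constants are given for 70 °C, and I want them in the coldest flask, ochre at 40 °C, where the reckoning can be done by hand.

    E ⇌ J (K1 = 1.4, k1 = 2.69 × 10⁻⁴ s⁻¹, Ea1 = 98.0 kJ mol⁻¹, ΔH1 = −32.0 kJ mol⁻¹)
    J + Z ⇌ L + Z, rate k2*[Z]*[J] forward; the back reaction follows from the equilibrium constant (K2 = 1.3, k2 = 0.256 L mol⁻¹ s⁻¹, Ea2 = 76.0 kJ mol⁻¹, ΔH2 = 43.0 kJ mol⁻¹)
    G ⇌ E, rate k3*(cs3 - [E]) while solid is left; crystals form when [E] > cs3 (cs3 = 0.40 M, k3 = 0.00401 s⁻¹)
    (constants at 70 °C)

| flask | G | Z | temperature | time |
|---|---|---|---|---|
| red | 0.72 M | 9.4 mM | 85 °C | 10 h |
| ochre | 0.72 M | 9.4 mM | 40 °C | 10 h |
| green | 0.72 M | 9.4 mM | 55 °C | 10 h |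
| grey | 0.72 M | 9.4 mM | 70 °C | 10 h |

- solid, in amounts per volume of the solution: G
- all constants are for 70 °C and move with temperature by the activation energies and enthalpies
- at the start none of G is in solution
- what has only dissolved of G counts as not reacted

- the flask with the highest amount of J, in percent of the G charged ("all alike" if they lie within 1.5 percentage points) (red / ochre / green / grey / all alike)
- final J, as a percentage of the G charged, in red
- final J, as a percentage of the G charged, in ochre
- final J, as a percentage of the G charged, in green
- final J, as a percentage of the G charged, in grey

For ochre I first need the rate constant of E to J. The equilibrium constant of J to L falls from 1.3 at the reference temperature to 0.307 in ochre. That fall scales with its enthalpy, so I can rescale it by activation energy over enthalpy, and this brings the rate constant of E to J from 2.69 × 10⁻⁴ s⁻¹ down to 0.0361 h⁻¹. Over the run this gives a reach of 0.361. The reach is that rate constant times the time: the share of a steady [E] that passes into J during the run.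

In the first instants of ochre, the gap between [E] and the solubility closes with a half-life of 2.88 min, far faster than E passes on. So [E] climbs to the solubility, 0.40 M, and stays pinned there while solid is left. [E] is what I freeze. Through the middle, neglecting the way back to E, the run passes the reach times that [E], which is 20.0% of the G charged. J does not keep all of this, since J passes into L with Z at a forward half-life near 1.03 h, shorter than the run. In ochre, E to J is slower than both the dissolving and the passing of J into L, which makes it the rate-limiting step. As an estimate, I let L stand to J at 0.307. At the end I expect ochre to hold 15.3% as J and 24.4% still as solid.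

The forecast puts ochre at 14.9%, between 14% and 16%, which is lower than my figure. It gives red 21.8%, green 42.9% and grey 33.2%, and names green as highest. Its ground for the cold flask is that “the slow first step leaves the run kinetically limited with solid still present”.

The simulation gives red 21.8%, ochre 14.8%, green 42.8% and grey 33.2%, so green stands highest. In ochre, J and L together hold 19.2% against my 20.0%, and G stands at 25.4%. The relaxation half-life of E and J there, both ways together, is 15.5 h, longer than the run, while J passes into L with a forward half-life of 1.0 h, shorter than the run. Read at 13.5 h, ochre's J has moved 5 points, out of the forecast's range. The neighbour of ochre is charged with 0.18 M of G, less than the solubility, and the same reach taken as a decay of [E] passes 30.3%, where that flask shows 29.3% passed on.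

All constants are those of an exercise; the run is a simulation.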